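In birch and elm target cannot pass 94.7% of the starting material charged, because each target takes up a second substrate, and that limiting reagent is charged below the starting material.

| flask | starting material | second substrate | scavenger | free enzyme | remark | time |
|---|---|---|---|---|---|---|
| west | 0.15 M | 0.142 M | 0.076 M | 15 µM | run made earlier |  |
| south-east | 0.15 M | 0.142 M | 0.25 M | 15 µM | run made earlier |  |
| birch | 0.15 M | 0.142 M | 0.150 M | 15 µM |  | 6.0 d |
| elm | 0.15 M | 0.142 M | 0.300 M | 15 µM |  | 6.0 d |

| run | time / d | starting material / % | target / % |
|---|---|---|---|
| west | 0.208 | 95.2 | 3.2 |
| west | 0.625 | 87.1 | 7.8 |
| west | 1.04 | 79.5 | 12.3 |
| west | 1.67 | 71.0 | 20.4 |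
| west | 2.50 | 62.0 | 28.2 |
| west | 3.00 | 57.0 | 32.5 |
| south-east | 0.500 | 90.6 | 5.5 |
| south-east | 1.04 | 83.5 | 12.6 |
| south-east | 1.67 | 76.7 | 20.0 |
| south-east | 2.08 | 72.4 | 23.9 |
| south-east | 2.50 | 68.8 | 28.9 |
| south-east | 3.00 | 64.7 | 32.4 |

(scatter of a reading: 0.5 percentage points)

- in percentages every species weighs as the starting material in it: one spent catalyst counts as two
- for first product the idle adduct is counted in
- reactions considered so far: second complex -> free enzyme + target; 2 second complex -> spent catalyst; starting material + free enzyme <-> first complex; first complex -> loaded enzyme + first product; second substrate + loaded enzyme <-> second complex; scavenger + first product -> scavenged by-product; starting material + first product <-> idle adduct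
- what has gone from starting material into another species counts as reacted, even if it can come back

* part of the starting material that has reacted at the end, birch
* part of the starting material that has reacted at the end, elm
* what raising the concentration of scavenger from its lowest to its highest value here does to the part of the starting material that has reacted (changes below 5 percentage points count as none) (it falls / no change / it rises)

I draw the target curve from both ends. The upper end is that ceiling. The lower end is the pair of readings at 3.00 d, 32.5% in west and 32.4% in south-east, close together although the scavenger differs. I let the distance to the ceiling shrink exponentially, and these readings give 7.15 d: this is the closing time, the time in which the distance of target from its ceiling falls by the factor e. The curve then starts with a slope of 0.132 /d, against 0.121 /d read over the first 1.04 d of south-east. It has no knee, passes half the charge at 5.37 d, and stands at 53.8% at 6.0 d.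

Reacted adds the gap between starting material lost and target, where the idle adduct sits: 10.5% in west and 2.90% in south-east. Multiplied by the equivalents of scavenger, these give 5.32% and 4.83%. So I take the gap as 5.08% divided by the equivalents and hold it until the end: 5.08% in birch, 2.54% in elm. My reckoning is 58.9% for birch and 56.3% for elm, apart by 2.5 percentage points, less than the 5 points that counts.

The forecast gives 55% for birch, 53.5% for elm and no change, lower than mine, and of the adduct it says: “By 6 d the rate has halved, so adduct is about 3% in birch and about 1% in elm.”

The flasks give 58.7% in birch and 56.6% in elm, with no change: the change is −2.1 points.

    second complex → free enzyme + target (k = 4.62 /min)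
    2 second complex → spent catalyst (k = 19.3 /M/min)
    starting material + free enzyme ⇌ first complex (K = 4.40 /M, k = 1150 /M/min)
    first complex → loaded enzyme + first product (k = 7.29 /min)
    second substrate + loaded enzyme ⇌ second complex (K = 2.90 /M, k = 6910 /M/min)
    scavenger + first product → scavenged by-product (k = 0.174 /M/min)
    starting material + first product ⇌ idle adduct, settled at all times (K = 170 /M)

At 6.00 d elm holds 55.3% target, against my 53.8% from the closing time. The answer for birch, already above the forecast's 55%, has moved by 5 points with free enzyme raised to 17.2 µM, which takes it further from that number. The neighbour flask is elm read at 4.0 d, before the 5.37 d crossing. The same closing time gives 40.6% target there. That flask holds 41.2% target, less than its 56.8% starting material.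

The data are calculated with made-up constants; noise was put on by code.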